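Ring A (C1–C5, C10; drimane numbering, C11 = OCH2 on C9) is closed last, through the C3–C4 bond. The route exploits the neopentyl carbinol C3(OH)–C4(CH3)2 of ring A, the retron of an isopropenyl group on C5 and an aldehyde at C3. Markovnikov hydrogen atom transfer to the isopropenyl group gives the tertiary C4 radical, which adds 6-exo to the aldehyde. One operation therefore closes ring A and creates the quaternary C4 and the C3 carbinol. The precursor is a keto aldehyde from (S)-carvone (ring B), alkylated twice at C10 with the 3-oxopropyl chain trans to the isopropenyl group, which fixes the trans ring fusion beforehand.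

Key step: step 4

Remark: the target SMILES is read as the trans-fused decalin of the ent-drimane series, (3S,5S,9R,10S), with the C3 hydroxyl axial (syn to H-5, anti to the C10 methyl) and C11 cis to the C10 methyl; ring B = C5–C10.

Step 1
Reactants: 1 (S)-(+)-carvone, (5S)-2-methyl-5-(prop-1-en-2-yl)cyclohex-2-en-1-one
Product: 3 (5S,6R)-2,6-dimethyl-5-(prop-1-en-2-yl)cyclohex-2-en-1-one (trans-6-methylcarvone; the cis epimer is equally usable), via lithium dienolate 2 (not isolated)
Conditions: LiN(i-Pr)2 (LDA), THF, −78 °C; then MeI, −78 → 0 °C
Reagents that add atoms: iodomethane, CI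
Why: Kinetic deprotonation at the alpha-prime carbon gives the cross-conjugated dienolate, which is C-methylated (enolate alkylation); the new centre at C10 forms mainly trans to the isopropenyl group but is erased in step 2.

Step 2
Reactants: 3 (5S,6R)-6-methylcarvone
Product: 5 (5R,6R)-2,6-dimethyl-6-(prop-2-en-1-yl)-5-(prop-1-en-2-yl)cyclohex-2-en-1-one (allyl trans to isopropenyl), via lithium enolate 4 (not isolated)
Conditions: LiN(i-Pr)2 (LDA), THF/DMPU, −78 → −20 °C; then allyl bromide, −78 °C → rt
Reagents that add atoms: allyl bromide, C=CCBr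
Why: A second alpha-prime enolate alkylation builds the quaternary C10; allyl bromide should approach the planar enolate on the face anti to the neighbouring isopropenyl group on C5, so the allyl chain (C1–C3) ends trans to the isopropenyl group (C4) and the C10 methyl cis to it.

Step 3
Reactants: 5 (5R,6R)-6-allyl-6-methylcarvone
Product: 6 3-[(1R,6R)-1,3-dimethyl-2-oxo-6-(prop-1-en-2-yl)cyclohex-3-en-1-yl]propanal
Conditions: PdCl2(PhCN)2 (10 mol %), CuCl2·2H2O (10 mol %), AgNO2 (5 mol %), O2 (1 atm), t-BuOH/MeNO2 15:1, rt
Reagents that add atoms: dioxygen, O=O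
Why: The nitrite-modified, aldehyde-selective (anti-Markovnikov) Wacker oxidation puts oxygen on the terminal carbon of the unbiased monosubstituted alkene, while the 1,1-disubstituted isopropenyl alkene and the conjugated enone alkene are poor substrates for oxypalladation.

Step 4
Reactants: 6 keto aldehyde
Product: 7 (5R,10R)-3-hydroxy-11-nordrim-7-en-9-one, i.e. (4aR,8aR)-6-hydroxy-2,5,5,8a-tetramethyl-4a,5,6,7,8,8a-hexahydronaphthalen-1(4H)-one (trans-fused; both C3 epimers)
Conditions: Fe(acac)3 (30 mol %), PhSiH3 (2.5 equiv, slow addition), EtOH/ethylene glycol 5:1, 0.02 M, 60 °C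
Reagents that add atoms: none
Why: An iron hydride formed from Fe(acac)3 and PhSiH3 transfers a hydrogen atom to the CH2 terminus of the isopropenyl group (Markovnikov MHAT), so the tertiary C4 radical, which then carries both C4 methyl groups, adds to the aldehyde carbon C3 and the alkoxy radical is reduced and protonated to the C3 alcohol. The closest known reaction type is the iron-catalysed HAT-initiated reductive radical cyclisation of alkene-tethered ketones, together with the analogous addition of unactivated alkenes to aldehydes. Ring A (C3, C4, C5, C10, C1, C2) closes in the 6-exo-trig mode onto C=O through a chair in which C4 on C5 and C1 on C10 are both equatorial on ring B, which is possible because they are trans, so the decalin should be trans-fused and C5 and C10 keep their configuration. C3 is the only new stereocentre and is only weakly controlled (alkoxy oxygen equatorial or axial in the chair), so a mixture of C3 epimers is expected and accepted, because both epimers are merged into one ketone in step 6 and C3 is set in step 7. The step needs chemoselective HAT to the electron-rich 1,1-disubstituted alkene beside the electron-poor trisubstituted enone alkene, and ring closure that outruns reduction of the C4 radical; the fully substituted radical centre, the quaternary C10 in the tether and high dilution should secure this.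

Step 5
Reactants: 7 hydroxy enone (both C3 epimers)
Product: 8 (5S,10R)-drima-7,9(11)-dien-3-ol (both C3 epimers)
Conditions: Ph3PCH3Br (4 equiv), KOt-Bu (4 equiv), toluene, 90 °C
Reagents that add atoms: methyltriphenylphosphonium bromide, C[P+](c1ccccc1)(c1ccccc1)c1ccccc1.[Br-]
Why: Wittig methylenation of the only carbonyl group; the C9 ketone cannot enolise towards the quaternary C10, the free hydroxyl is carried as its alkoxide by the excess ylide, heat drives the hindered ketone, and no stereocentre is formed.

Step 6
Reactants: 8 dienol (both C3 epimers)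
Product: 9 (5S,10R)-drima-7,9(11)-dien-3-one
Conditions: Dess–Martin periodinane, CH2Cl2, rt
Reagents that add atoms: none
Why: Dess–Martin oxidation of the secondary alcohol under neutral conditions merges both C3 epimers into one ketone and leaves the conjugated diene untouched.

Step 7
Reactants: 9 dienone
Product: 10 (3S,5S,10R)-drima-7,9(11)-dien-3-ol (axial hydroxyl)
Conditions: LiBH(s-Bu)3 (L-Selectride), THF, −78 → 0 °C; then H2O
Reagents that add atoms: none
Why: Reagent-controlled ketone reduction: the bulky trialkylborohydride should attack the 4,4-dimethyl-3-ketone along the equatorial trajectory, as in selectride reductions of 4,4-dimethyl-3-oxo terpenoids, so the C3 hydroxyl ends axial (syn to H-5, anti to the C10 methyl), which is the (3S) configuration of the target.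

Step 8
Reactants: 10 axial dienol
Product: 12 (3S,5S,9R,10R)-drim-7-ene-3,11-diol, via borane adduct 11 (not isolated)
Conditions: 9-BBN (2.5 equiv), THF, 0 °C → rt; then NaOH, H2O2, 0 °C
Reagents that add atoms: hydrogen peroxide, OO
Why: Hydroboration–oxidation: 9-BBN should add to the terminal exocyclic C9=C11 bond of the conjugated diene with boron on C11 and leave the trisubstituted C7=C8 bond, and hydrogen is delivered to C9 on the face anti to the axial C10 methyl, which sets (9R) with the CH2OH group equatorial and cis to that methyl.

Step 9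
Reactants: 12 diol; 13 umbelliferone (7-hydroxy-2H-chromen-2-one)
Product: 14 7-{[(3S,5S,9R,10R)-3-hydroxydrim-7-en-11-yl]oxy}-2H-chromen-2-one
Conditions: PPh3, DIAD, THF, 0 → 50 °C
Reagents that add atoms: none
Why: Mitsunobu etherification: the primary C11 hydroxyl is activated in preference to the axial neopentyl C3 hydroxyl and is displaced by the acidic phenol (pKa about 8) under neutral conditions; no stereocentre is touched.

Step 10
Reactants: 14 aryl ether
Product: 15 ferocaulidin, 7-{[(3S,5S,9R,10S)-3-hydroxy-6-oxodrim-7-en-11-yl]oxy}-2H-chromen-2-one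
Conditions: Rh2(cap)4 (cap = caprolactamate, 1 mol %), t-BuOOH (70 % in water, 5 equiv), 1,2-dichloroethane, 40 °C
Reagents that add atoms: tert-butyl hydroperoxide, CC(C)(C)OO
Why: Allylic C–H oxidation by the tert-butylperoxyl radical should convert C6, the only methylene allylic to C7=C8, into the enone carbonyl; the hindered axial C3 carbinol is not expected to be oxidised, and the base-free medium leaves C5 (trans from step 2 and now alpha to the ketone), C9 and the aryl ether untouched.

Compound list
1 | (S)-(+)-carvone | CC1=CC[C@@H](CC1=O)C(C)=C | starting material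
2 | lithium cross-conjugated dienolate of 1 | CC1=CC[C@H](C(C)=C)C=C1O[Li] | intermediate
3 | (5S,6R)-6-methylcarvone | CC1=CC[C@H](C(C)=C)[C@@H](C)C1=O | intermediate
4 | lithium enolate of 3 | CC1=CC[C@H](C(C)=C)C(C)=C1O[Li] | intermediate
5 | (5R,6R)-6-allyl-6-methylcarvone | CC1=CC[C@H](C(C)=C)[C@@](C)(CC=C)C1=O | intermediate
6 | 3-[(1R,6R)-1,3-dimethyl-2-oxo-6-(prop-1-en-2-yl)cyclohex-3-en-1-yl]propanal | CC1=CC[C@H](C(C)=C)[C@@](C)(CCC=O)C1=O | intermediate
7 | (5R,10R)-3-hydroxy-11-nordrim-7-en-9-one (both C3 epimers) | CC1=CC[C@@H]2C(C)(C)C(O)CC[C@@]2(C)C1=O | intermediate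
8 | (5S,10R)-drima-7,9(11)-dien-3-ol (both C3 epimers) | CC1=CC[C@@H]2C(C)(C)C(O)CC[C@@]2(C)C1=C | intermediate
9 | (5S,10R)-drima-7,9(11)-dien-3-one | CC1=CC[C@@H]2C(C)(C)C(=O)CC[C@@]2(C)C1=C | intermediate
10 | (3S,5S,10R)-drima-7,9(11)-dien-3-ol | CC1=CC[C@@H]2C(C)(C)[C@@H](O)CC[C@@]2(C)C1=C | intermediate
11 | C11 B-alkyl-9-BBN adduct of 10, C3 hydroxyl as its 9-BBN borinate | CC1=CC[C@@H]2C(C)(C)[C@@H](OB3C4CCCC3CCC4)CC[C@@]2(C)[C@@H]1CB1C2CCCC1CCC2 | intermediate
12 | (3S,5S,9R,10R)-drim-7-ene-3,11-diol | CC1=CC[C@@H]2C(C)(C)[C@@H](O)CC[C@@]2(C)[C@@H]1CO | intermediate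
13 | umbelliferone | Oc1ccc2ccc(=O)oc2c1 | starting material
14 | 7-{[(3S,5S,9R,10R)-3-hydroxydrim-7-en-11-yl]oxy}-2H-chromen-2-one | CC1=CC[C@@H]2C(C)(C)[C@@H](O)CC[C@@]2(C)[C@@H]1COc1ccc2ccc(=O)oc2c1 | intermediate
15 | ferocaulidin | CC1=CC(=O)[C@@H]2C(C)(C)[C@@H](O)CC[C@@]2(C)[C@@H]1COc1ccc2ccc(=O)oc2c1 | target

Total step count: 10. Longest linear sequence: 10 steps, from 1.

Steps most likely to fail

Step 4. The addition of the C4 radical to the aldehyde is reversible: the cyclised alkoxy radical may fragment back faster than it is reduced, and the open-chain radical is then drained by simple hydrogenation of the isopropenyl group. The fallback sets out from 6 and comes back at 7. The aldehyde of 6 is converted with I2 and aqueous NH3 in THF into the nitrile F1. The same Fe(acac)3/PhSiH3 conditions then close ring A by addition of the C4 radical to the nitrile carbon, a known HAT radical cyclisation onto nitriles in which the iminyl radical is reduced and does not fragment. This gives the cyclic ketimine F2, which dilute HCl work-up hydrolyses to the diketone F3. NaBH4 in CH2Cl2/MeOH at −78 °C should reduce the saturated C3 ketone in preference to the hindered conjugated C9 ketone and returns the route at 7 (as its equatorial C3 epimer).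

Step 10. Hydrogen abstraction may occur at the tertiary allylic C9–H instead of C6, leading to transposed 8-en-7-one products, or the free C3 carbinol may be over-oxidised. The fallback sets out from 14 and comes back at 15. The C3 hydroxyl is silylated (TBSOTf, 2,6-lutidine, CH2Cl2) to the silyl ether F4. C6 is then oxidised with CrO3/3,5-dimethylpyrazole (CH2Cl2, −20 °C), the classical chromium oxidation of 7-ene terpenoids to 7-en-6-ones, to the silyl ether enone F5. HF·pyridine in THF removes the silyl group under acidic conditions, which endanger neither C5 nor the aryl ether, and gives 15.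

Step 3. The oxypalladation may lose its regioselectivity (Markovnikov attack giving the methyl ketone) or the allyl double bond may migrate. The fallback sets out from 5 and comes back at 6. Hydroboration with pinacolborane catalysed by RhCl(PPh3)3 in THF is selective for the monosubstituted alkene over the 1,1-disubstituted one and spares the ketone; it gives the pinacol boronate F6. Oxidation with NaBO3·4H2O in THF/H2O gives the primary alcohol F7, and Dess–Martin periodinane gives 6.

Further compounds
F1 | step 4 | 3-[(1R,6R)-1,3-dimethyl-2-oxo-6-(prop-1-en-2-yl)cyclohex-3-en-1-yl]propanenitrile | CC1=CC[C@H](C(C)=C)[C@@](C)(CCC#N)C1=O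
F2 | step 4 | (5R,10R)-3-imino-11-nordrim-7-en-9-one | CC1=CC[C@@H]2C(C)(C)C(=N)CC[C@@]2(C)C1=O
F3 | step 4 | (5R,10R)-11-nordrim-7-ene-3,9-dione | CC1=CC[C@@H]2C(C)(C)C(=O)CC[C@@]2(C)C1=O
F4 | step 10 | 3-O-tert-butyldimethylsilyl ether of 14 | CC1=CC[C@@H]2C(C)(C)[C@@H](O[Si](C)(C)C(C)(C)C)CC[C@@]2(C)[C@@H]1COc1ccc2ccc(=O)oc2c1
F5 | step 10 | 3-O-tert-butyldimethylsilyl ether of 15 | CC1=CC(=O)[C@@H]2C(C)(C)[C@@H](O[Si](C)(C)C(C)(C)C)CC[C@@]2(C)[C@@H]1COc1ccc2ccc(=O)oc2c1
F6 | step 3 | pinacol boronate from terminal hydroboration of 5 | CC1=CC[C@H](C(C)=C)[C@@](C)(CCCB2OC(C)(C)C(C)(C)O2)C1=O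
F7 | step 3 | (5R,6R)-6-(3-hydroxypropyl)-2,6-dimethyl-5-(prop-1-en-2-yl)cyclohex-2-en-1-one | CC1=CC[C@H](C(C)=C)[C@@](C)(CCCO)C1=O
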